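**Retrosynthetic overview**
- The seven-membered depsidone ring (ring B) is opened twice: the lactone C–O bond by a carbonylative ring closure of an aryl bromide onto the C7 phenol, and the diaryl ether by an SNAr reaction of the C6 phenol of a chromanone with a 2-fluorobenzaldehyde (ring A).
- The chromanone (benzo ring C plus pyranone ring D) is cut at the aryl C8a–O1 bond and the aryl C4a–C4 (acyl) bond, giving an aryne and methyl 3-hydroxy-3-methylbutanoate.
- Enabling feature: C8a (O-bearing) and C4a (acyl-bearing) are ortho carbons of ring C and map onto the two carbons of an aryne, while O1–C2(CH3)2–C3–C4(=O) is an intact β-hydroxy ester with a nucleophilic O and an electrophilic acyl carbon in a 1,3-relationship. The C5 methyl next to C4a is carried as chlorine to polarise the aryne and is exchanged for methyl afterwards.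
- Order of ring formation: ring C (from an isovanillin derivative) → ring D (key step) → ring A attached through the ether → ring B last.

Key step: step 5

Assumption: the target has no stereocentre, so no stereocontrol is required; compounds 1, 9 and 15 are taken as catalogue compounds.

**Step 1**
Reactants: 1 2-chloro-3-hydroxy-4-methoxybenzaldehyde
Product: 2 3-(benzyloxy)-2-chloro-4-methoxybenzaldehyde
Conditions: BnBr, K2CO3, DMF, 50 °C
Reagents that add atoms: benzyl bromide, BrCc1ccccc1
Why: Williamson etherification of the only phenol should proceed cleanly and masks the oxygen that later becomes the diaryl ether oxygen.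

**Step 2**
Reactants: 2 3-(benzyloxy)-2-chloro-4-methoxybenzaldehyde
Product: 4 3-(benzyloxy)-2-chloro-4-methoxyphenol, via aryl formate 3 (not isolated)
Conditions: mCPBA, CH2Cl2, 0 °C to rt; then K2CO3 (cat.), MeOH, rt
Reagents that add atoms: mCPBA, O=C(OO)c1cccc(Cl)c1
Why: Baeyer–Villiger (Dakin-type) oxidation should favour migration of the electron-rich para-methoxyaryl group, and the formate is then cleaved by methanolysis.

**Step 3**
Reactants: 4 3-(benzyloxy)-2-chloro-4-methoxyphenol
Product: 5 3-(benzyloxy)-6-bromo-2-chloro-4-methoxyphenol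
Conditions: NBS (1.0 equiv), MeCN, 0 °C
Reagents that add atoms: N-bromosuccinimide, O=C1CCC(=O)N1Br
Why: Electrophilic aromatic bromination should occur at C6, the only free position that is ortho to the hydroxyl and para to the benzyloxy group.

**Step 4**
Reactants: 5 3-(benzyloxy)-6-bromo-2-chloro-4-methoxyphenol
Product: 8 3-(benzyloxy)-2-chloro-4-methoxy-6-(trimethylsilyl)phenyl trifluoromethanesulfonate, via silyl ether 6 (not isolated), via lithium silylphenoxide 7 (not isolated)
Conditions: (Me3Si)2NH, THF, 70 °C, concentrate; then n-BuLi, THF, −78 °C; then Tf2O, −78 to 0 °C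
Reagents that add atoms: hexamethyldisilazane, C[Si](C)(C)N[Si](C)(C)C; trifluoromethanesulfonic anhydride, O=S(=O)(OS(=O)(=O)C(F)(F)F)C(F)(F)F
Why: O-silylation, bromine–lithium exchange, retro-Brook 1,3-migration of silicon from O to C and O-triflation form the standard sequence to ortho-silylaryl triflates, and the aryl chloride should be inert to n-BuLi at −78 °C.

**Step 5**
Reactants: 8 3-(benzyloxy)-2-chloro-4-methoxy-6-(trimethylsilyl)phenyl trifluoromethanesulfonate; 9 methyl 3-hydroxy-3-methylbutanoate
Product: 12 6-(benzyloxy)-5-chloro-7-methoxy-2,2-dimethylchroman-4-one, via aryne 10 (not isolated), via aryl cesium ester 11 (not isolated)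
Conditions: CsF (4 equiv), THF, 65 °C
Reagents that add atoms: none
Why: Proposed new method: fluoride unmasks aryne 10 from 8 and generates the cesium alkoxide of 9; the tertiary alkoxide adds to the aryne carbon remote from chlorine (new aryl C8a–O1 bond), and the resulting aryl anion 11 attacks the tethered methyl ester and expels methoxide (new aryl C4a–C4 bond), closing ring D by a 6-exo-trig acyl substitution. The closest known reaction type is the fluoride-mediated annulation of arynes with methyl salicylates to xanthones, together with the formal insertion of arynes into carboxylic acids and β-lactams; an aliphatic tertiary β-hydroxy ester has not been used in this way. No stereocentre is formed. The step needs O-attack at the future C8a and C-acylation at the future C4a, and this is secured by the C–Cl bond next to the aryne, whose inductive pull distorts the triple bond so that the nucleophile enters meta to chlorine and the anion develops ortho to it, reinforced by the bulk of the tertiary alkoxide. It also needs acyl capture to outrun protonation of the aryl anion, which the aprotic medium and the six-membered transition state should favour.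

**Step 6**
Reactants: 12 6-(benzyloxy)-5-chloro-7-methoxy-2,2-dimethylchroman-4-one
Product: 13 6-(benzyloxy)-7-methoxy-2,2,5-trimethylchroman-4-one
Conditions: MeB(OH)2, Pd(OAc)2 (5 mol%), SPhos (10 mol%), K3PO4, toluene/H2O, 100 °C
Reagents that add atoms: methylboronic acid, CB(O)O
Why: Suzuki–Miyaura methylation should work on this aryl chloride because the ortho ketone assists oxidative addition to zerovalent palladium and the bulky biaryl phosphine tolerates the two ortho substituents.

**Step 7**
Reactants: 13 6-(benzyloxy)-7-methoxy-2,2,5-trimethylchroman-4-one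
Product: 14 6-hydroxy-7-methoxy-2,2,5-trimethylchroman-4-one
Conditions: H2 (1 atm), Pd/C, EtOAc, rt
Reagents that add atoms: none
Why: Hydrogenolysis of the benzyl ether should free only the C6 phenol, leaving the C7 methyl ether and the aryl ketone untouched under mild conditions.

**Step 8**
Reactants: 15 2,6-difluoro-4-methylbenzaldehyde
Product: 16 2-fluoro-6-methoxy-4-methylbenzaldehyde
Conditions: NaOMe (1.05 equiv), MeOH, 0 °C to rt
Reagents that add atoms: sodium methoxide, [Na+].[O-]C
Why: Nucleophilic aromatic substitution ortho to the formyl group should stop after one exchange because the new methoxy group deactivates the ring.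

**Step 9**
Reactants: 16 2-fluoro-6-methoxy-4-methylbenzaldehyde
Product: 17 3-bromo-2-fluoro-6-methoxy-4-methylbenzaldehyde
Conditions: NBS, CF3CO2H (cat.), MeCN, rt
Reagents that add atoms: N-bromosuccinimide, O=C1CCC(=O)N1Br
Why: Electrophilic aromatic bromination should go para to the methoxy group (C3), which is also meta to the formyl group.

**Step 10**
Reactants: 14 6-hydroxy-7-methoxy-2,2,5-trimethylchroman-4-one; 17 3-bromo-2-fluoro-6-methoxy-4-methylbenzaldehyde
Product: 18 3-bromo-6-methoxy-2-[(7-methoxy-2,2,5-trimethyl-4-oxochroman-6-yl)oxy]-4-methylbenzaldehyde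
Conditions: Cs2CO3, DMF, 90 °C
Reagents that add atoms: none
Why: SNAr diaryl ether formation should take place at the fluorine, which is activated by the ortho formyl group and the ortho bromine, while the bromide itself is not displaced.

**Step 11**
Reactants: 18 3-bromo-6-methoxy-2-[(7-methoxy-2,2,5-trimethyl-4-oxochroman-6-yl)oxy]-4-methylbenzaldehyde
Product: 19 3-bromo-6-hydroxy-2-[(7-hydroxy-2,2,5-trimethyl-4-oxochroman-6-yl)oxy]-4-methylbenzaldehyde
Conditions: BBr3, CH2Cl2, −78 °C to rt; then H2O
Reagents that add atoms: none
Why: Lewis acid cleavage of aryl methyl ethers should remove both methyl groups, the one ortho to the formyl group by chelation and the one para to the ketone on warming.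

**Step 12**
Reactants: 19 3-bromo-6-hydroxy-2-[(7-hydroxy-2,2,5-trimethyl-4-oxochroman-6-yl)oxy]-4-methylbenzaldehyde
Product: 20 Mollicellin A
Conditions: CO (1 atm), Pd(OAc)2 (5 mol%), Xantphos (10 mol%), Et3N, toluene, 100 °C
Reagents that add atoms: carbon monoxide, [C-]#[O+]
Why: Palladium-catalysed carbonylative lactonisation (intramolecular aryloxycarbonylation) should proceed by oxidative addition of zerovalent palladium to the C–Br bond, CO insertion and capture of the acyl palladium by the C7 phenol, the only hydroxyl that can reach it, closing ring B.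

**Compound list**
1 | 2-chloro-3-hydroxy-4-methoxybenzaldehyde | COc1ccc(C=O)c(Cl)c1O | starting material
2 | 3-(benzyloxy)-2-chloro-4-methoxybenzaldehyde | COc1ccc(C=O)c(Cl)c1OCc1ccccc1 | intermediate
3 | 3-(benzyloxy)-2-chloro-4-methoxyphenyl formate | COc1ccc(OC=O)c(Cl)c1OCc1ccccc1 | intermediate
4 | 3-(benzyloxy)-2-chloro-4-methoxyphenol | COc1ccc(O)c(Cl)c1OCc1ccccc1 | intermediate
5 | 3-(benzyloxy)-6-bromo-2-chloro-4-methoxyphenol | COc1cc(Br)c(O)c(Cl)c1OCc1ccccc1 | intermediate
6 | [3-(benzyloxy)-6-bromo-2-chloro-4-methoxyphenoxy]trimethylsilane | COc1cc(Br)c(O[Si](C)(C)C)c(Cl)c1OCc1ccccc1 | intermediate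
7 | lithium 3-(benzyloxy)-2-chloro-4-methoxy-6-(trimethylsilyl)phenoxide | [Li+].COc1cc([Si](C)(C)C)c([O-])c(Cl)c1OCc1ccccc1 | intermediate
8 | 3-(benzyloxy)-2-chloro-4-methoxy-6-(trimethylsilyl)phenyl trifluoromethanesulfonate | COc1cc([Si](C)(C)C)c(OS(=O)(=O)C(F)(F)F)c(Cl)c1OCc1ccccc1 | intermediate
9 | methyl 3-hydroxy-3-methylbutanoate | COC(=O)CC(C)(C)O | starting material
10 | 4-(benzyloxy)-3-chloro-5-methoxybenzyne (1,2-didehydrobenzene) | COC1=CC#CC(Cl)=C1OCc1ccccc1 | intermediate
11 | methyl 3-[4-(benzyloxy)-3-chloro-2-cesio-5-methoxyphenoxy]-3-methylbutanoate | [Cs+].COC(=O)CC(C)(C)Oc1cc(OC)c(OCc2ccccc2)c(Cl)[c-]1 | intermediate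
12 | 6-(benzyloxy)-5-chloro-7-methoxy-2,2-dimethylchroman-4-one | CC1(C)CC(=O)c2c(Cl)c(OCc3ccccc3)c(OC)cc2O1 | intermediate
13 | 6-(benzyloxy)-7-methoxy-2,2,5-trimethylchroman-4-one | CC1(C)CC(=O)c2c(C)c(OCc3ccccc3)c(OC)cc2O1 | intermediate
14 | 6-hydroxy-7-methoxy-2,2,5-trimethylchroman-4-one | CC1(C)CC(=O)c2c(C)c(O)c(OC)cc2O1 | intermediate
15 | 2,6-difluoro-4-methylbenzaldehyde | Cc1cc(F)c(C=O)c(F)c1 | starting material
16 | 2-fluoro-6-methoxy-4-methylbenzaldehyde | COc1cc(C)cc(F)c1C=O | intermediate
17 | 3-bromo-2-fluoro-6-methoxy-4-methylbenzaldehyde | COc1cc(C)c(Br)c(F)c1C=O | intermediate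
18 | 3-bromo-6-methoxy-2-[(7-methoxy-2,2,5-trimethyl-4-oxochroman-6-yl)oxy]-4-methylbenzaldehyde | COc1cc(C)c(Br)c(Oc2c(C)c3C(=O)CC(C)(C)Oc3cc2OC)c1C=O | intermediate
19 | 3-bromo-6-hydroxy-2-[(7-hydroxy-2,2,5-trimethyl-4-oxochroman-6-yl)oxy]-4-methylbenzaldehyde | Cc1cc(O)c(C=O)c(Oc2c(C)c3C(=O)CC(C)(C)Oc3cc2O)c1Br | intermediate
20 | Mollicellin A | Cc1cc(O)c(C=O)c2c1C(=O)Oc1cc3c(c(C)c1O2)C(=O)CC(C)(C)O3 | target

**Step count**
Total: 12 steps. Longest linear sequence: 10 steps (steps 1 to 7, then 10 to 12, from compound 1).

**Steps most likely to fail**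

Step 5 (key step). The aryl anion may be protonated by the hydroxy ester before it reaches the ester carbonyl, so that only O-arylation occurs, or the cesium alkoxide may fragment by retro-aldol cleavage before it meets the aryne. The fallback uses the known insertion of arynes into carboxylic acids and sets out from 8. Heating 8 with 3-methylbut-2-enoic acid and CsF in THF at 125 °C in a sealed tube should add the carboxylate to the same aryne carbon (the chlorine exerts the same control) and shift the acyl group from O to C through a four-membered intermediate. This gives the ortho-hydroxyaryl enone 1-[3-(benzyloxy)-2-chloro-6-hydroxy-4-methoxyphenyl]-3-methylbut-2-en-1-one F1, which should close in the flask by intramolecular oxa-Michael addition. The fallback comes back to the route at 12.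

Step 10. The doubly ortho-substituted phenoxide may attack the flanked aryl fluoride too slowly, and base-mediated aldol condensation between C3 of the chromanone and the aldehyde may then take over. The fallback forms the ester first and closes the ether intramolecularly, the classical depsidone ring closure; it sets out from 14 and 17.
- Cleavage of the methyl ether of 14 with BBr3 should give the catechol 6,7-dihydroxy-2,2,5-trimethylchroman-4-one F2.
- Palladium-catalysed hydroxycarbonylation of 17 (Pd(OAc)2, Xantphos, CO, Et3N, H2O, dioxane) should give 2-fluoro-3-formyl-4-methoxy-6-methylbenzoic acid F3.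
- Carbodiimide esterification (EDC, DMAP, CH2Cl2) should acylate the C7 hydroxyl of F2, which is para to the ketone and therefore the more acidic and less hindered one, giving the depside 6-hydroxy-2,2,5-trimethyl-4-oxochroman-7-yl 2-fluoro-3-formyl-4-methoxy-6-methylbenzoate F4. Acyl migration between the two catechol oxygens remains a risk at this point.
- K2CO3 in DMF should then close the seven-membered ring by intramolecular SNAr to give O-methyl mollicellin A F5.
- BCl3 in CH2Cl2 should cleave the methyl ether ortho to the formyl group. The fallback comes back to the route at 20.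

Step 12. Oxidative addition to the hindered, electron-rich aryl bromide bearing a free para hydroxyl may be slow, so that hydrodebromination or intermolecular ester formation through the ring A phenol competes with ring closure. The fallback carbonylates before the phenols are freed and closes the lactone by dehydration; it sets out from 18.
- Hydroxycarbonylation of 18 (Pd(OAc)2, Xantphos, CO, Et3N, H2O, dioxane) should give 3-formyl-4-methoxy-2-[(7-methoxy-2,2,5-trimethyl-4-oxochroman-6-yl)oxy]-6-methylbenzoic acid F6.
- BBr3 should then cleave both methyl ethers to give 3-formyl-4-hydroxy-2-[(7-hydroxy-2,2,5-trimethyl-4-oxochroman-6-yl)oxy]-6-methylbenzoic acid F7.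
- Trifluoroacetic anhydride in toluene should lactonise F7 onto the C7 phenol. The fallback comes back to the route at 20.

**Further compounds**
F1 | step 5 | 1-[3-(benzyloxy)-2-chloro-6-hydroxy-4-methoxyphenyl]-3-methylbut-2-en-1-one | CC(C)=CC(=O)c1c(O)cc(OC)c(OCc2ccccc2)c1Cl
F2 | step 10 | 6,7-dihydroxy-2,2,5-trimethylchroman-4-one | CC1(C)CC(=O)c2c(C)c(O)c(O)cc2O1
F3 | step 10 | 2-fluoro-3-formyl-4-methoxy-6-methylbenzoic acid | COc1cc(C)c(C(=O)O)c(F)c1C=O
F4 | step 10 | 6-hydroxy-2,2,5-trimethyl-4-oxochroman-7-yl 2-fluoro-3-formyl-4-methoxy-6-methylbenzoate | COc1cc(C)c(C(=O)Oc2cc3OC(C)(C)CC(=O)c3c(C)c2O)c(F)c1C=O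
F5 | step 10 | O-methyl mollicellin A | Cc1cc(OC)c(C=O)c2c1C(=O)Oc1cc3c(c(C)c1O2)C(=O)CC(C)(C)O3
F6 | step 12 | 3-formyl-4-methoxy-2-[(7-methoxy-2,2,5-trimethyl-4-oxochroman-6-yl)oxy]-6-methylbenzoic acid | COc1cc(C)c(C(=O)O)c(Oc2c(C)c3C(=O)CC(C)(C)Oc3cc2OC)c1C=O
F7 | step 12 | 3-formyl-4-hydroxy-2-[(7-hydroxy-2,2,5-trimethyl-4-oxochroman-6-yl)oxy]-6-methylbenzoic acid | Cc1cc(O)c(C=O)c(Oc2c(C)c3C(=O)CC(C)(C)Oc3cc2O)c1C(=O)O
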